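(All runs were generated by integration on assumed constants; noise was put on by code.)

The vessel is closed, stirred and held at one temperature, so I describe each flask by its time and its heat. I give amounts as fractions of the charge, and I assume first-order steps, which would make those fractions independent of the charge.

| flask | starting material | temperature | remark | time |
|---|---|---|---|---|
| spring | 11 mM | 6 °C | run made earlier |  |
| dawn | 16 mM | 31 °C | run made earlier |  |
| Tuesday's | 22 mM | 40 °C |  | 2.5 d |
| Saturday's | 22 mM | 25 °C |  | 2.5 d |
| Friday's | 22 mM | 10 °C |  | 2.5 d |
| Sunday's | 22 mM | −5 °C |  | 2.5 d |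

| run | time / d | target / % | starting material / % |
|---|---|---|---|
| spring | 1.04 | 0.1 | 94.2 |
| spring | 2.50 | 0 | 84.4 |
| spring | 3.00 | 0.4 | 81.9 |
| spring | 6.00 | 0 | 65.3 |
| spring | 15.0 | 0 | 36.6 |
| dawn | 0.333 | 0.9 | 36.3 |
| dawn | 1.04 | 0.1 | 6.6 |
| dawn | 2.08 | 2.5 | 3.7 |
| dawn | 2.50 | 3.7 | 1.8 |
| dawn | 4.00 | 8.0 | 1.4 |

(standard deviation of a reading: 0.5 percentage points)

- the numbers in the tables scatter by 0.5 percentage points (one standard deviation)
- reactions considered so far: starting material <-> dormant form; intermediate A -> intermediate B; intermediate C -> target; intermediate B -> intermediate C; intermediate B -> decomposed reagent; starting material -> intermediate A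

- the flask with the highest amount of target, in percent of the starting material charged ("all alike" if they lie within 1.5 percentage points) (Tuesday's / Saturday's / Friday's / Sunday's / all alike)
- final target, as a percentage of the starting material charged, in Tuesday's
- final target, as a percentage of the starting material charged, in Saturday's
- final target, as a percentage of the starting material charged, in Friday's
- final target, as a percentage of the starting material charged, in Sunday's

Starting material falls to 36.6% at 15.0 d in the spring run and to 36.3% at 0.333 d in the dawn run. These read as constants of 0.0670 d⁻¹ and 3.04 d⁻¹, and so as an activation energy of 108 kJ mol⁻¹. I assume the later steps share it. Then 2.5 d at 40 °C in Tuesday's is worth 8.51 d of the dawn run. I call this count dawn-days, the time at the dawn temperature that does the same work, the usual equivalent time.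

In the dawn run, target climbs from 3.7% to 8.0% between 2.50 d and 4.00 d, which is 0.0287 d⁻¹ of the charge per day. Carried straight on to Tuesday's dawn-days, that line gives 20.9%.

The weak link is the straight line, which holds the feed constant. At 4.00 d everything that is neither starting material nor target is 90.6% of the charge. That figure also counts dormant form and decomposed reagent, which the dawn run does not report, so I can use it as a ceiling on the stock still on its way to target. I put the first answer back in, letting the feed shrink by what that line draws from this ceiling, and get 20.0%. I commit to that for Tuesday's as a figure on the high side, since the stock I used is a ceiling.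

Saturday's gets 1.06 d, close to the dawn reading at 1.04 d, where target stood at 0.1%. Friday's gets 0.106 d and Sunday's 0.00820 d, so I expect about zero in those two.

The forecast names Tuesday's, with 18% there, 0.3% in Saturday's, 0% in Friday's and 0% in Sunday's, and adds: “This is uncertain because the decomposition branch could cut it.”

The flasks give 15.4% in Tuesday's, 0.501% in Saturday's, 0% in Friday's and 0% in Sunday's, so the highest is Tuesday's.

    starting material ⇌ dormant form (K = 2.90, k = 3.30 × 10⁻⁴ min⁻¹, Ea = 108 kJ mol⁻¹, ΔH = −12.0 kJ mol⁻¹)
    intermediate A → intermediate B (k = 8.00 × 10⁻⁵ min⁻¹, Ea = 102 kJ mol⁻¹)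
    intermediate C → target (k = 2.70 × 10⁻⁴ min⁻¹, Ea = 106 kJ mol⁻¹)
    intermediate B → intermediate C (k = 2.10 × 10⁻⁴ min⁻¹, Ea = 100 kJ mol⁻¹)
    intermediate B → decomposed reagent (k = 6.30 × 10⁻⁴ min⁻¹, Ea = 108 kJ mol⁻¹)
    starting material → intermediate A (k = 6.20 × 10⁻⁴ min⁻¹, Ea = 108 kJ mol⁻¹)
    (constants at 25 °C)

At 1.25 d Tuesday's has 4.25 d dawn-days and holds 7.37% target, beside the dawn reading of 8.0% at 4.00 d. From there to its end Tuesday's gains 0.0190 d⁻¹ per dawn-day, less than the dawn run's 0.0287 d⁻¹, while intermediate A falls from 39.2% to 18.6%. Friday's at 25.0 d has 1.06 d dawn-days, about the same as Saturday's at its end. It holds 52.5% intermediate A against Saturday's 54.6%, and 0.665% target against Saturday's 0.501%.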